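## Retrosynthetic overview

1. 12 ⇒ syn-diol 10. Both acetates go on last, and the phenol is unmasked in the same flask.
2. Key disconnection C3–C4 (10 ⇒ 9). A configurationally defined α-oxygenated carbanion at C3 (lithiated carbamate 8, a carbinol carbon used as the nucleophile) attacks the CH2 terminus of (S)-1,2-epoxynonane 7. In normal reactivity both carbons are electrophiles, and no ketone or later reduction is needed.
3. C3 (R) is set by (−)-sparteine-controlled deprotonation of carbamate 3, which is made in one flask from dihydroconiferyl alcohol 1. C5 (S) comes from (S)-epichlorohydrin 4 and hexylmagnesium bromide 5.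
4. Rings: none is built for the target. The arene is bought, and the only ring made (the oxirane of 7) is opened again in the key step.

Assumption: 1, 4, 5 (as its ether solution) and (−)-sparteine are bought; C1–C12 number the dodecane chain of the target, with C1 benzylic.

## Route

**Step 1**
Reactants: 1 4-(3-hydroxypropyl)-2-methoxyphenol (dihydroconiferyl alcohol)
Product: 3 O-[3-(3-methoxy-4-triisopropylsilyloxyphenyl)propyl] N,N-diisopropylcarbamate, via silyl ether alcohol 2 (not isolated)
Conditions: NaH (1.0 equiv), TIPSCl (1.0 equiv), THF, 0 °C to rt; then iPr2NCOCl, Et3N, reflux, 24 h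
Reagents that add atoms: triisopropylsilyl chloride CC(C)[Si](Cl)(C(C)C)C(C)C; N,N-diisopropylcarbamoyl chloride CC(C)N(C(C)C)C(=O)Cl
Why: One equivalent of NaH deprotonates only the phenol (pKa about 10 against about 16), so only the phenoxide is silylated (chemoselective O-silylation), and the remaining neutral primary alcohol is then acylated without any alkoxide being formed (O-carbamoylation); no stereocentre is formed.

**Step 2**
Reactants: 4 (S)-epichlorohydrin; 5 n-hexylmagnesium bromide
Product: 7 (S)-2-heptyloxirane [(S)-1,2-epoxynonane], via chlorohydrin 6 (not isolated)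
Conditions: CuI (10 mol %), THF, −40 to 0 °C; then aq NaOH, rt
Reagents that add atoms: none
Why: Copper-catalysed Grignard opening of the oxirane at its unsubstituted carbon, followed by intramolecular Williamson closure onto CH2Cl, never touches the C–O stereocentre, so the (S) centre of 4 becomes the (S) centre of 7 (the future C5).

**Step 3 (key step)**
Reactants: 3 carbamate (1.3 equiv); 7 (S)-2-heptyloxirane (1.0 equiv)
Product: 9 (3R,5S)-5-hydroxy-1-[3-methoxy-4-(triisopropylsilyloxy)phenyl]dodecan-3-yl N,N-diisopropylcarbamate, via lithiated carbamate 8 (not isolated)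
Conditions: s-BuLi (1.25 equiv), (−)-sparteine (1.3 equiv), Et2O, −78 °C, 5 h; then 7, BF3·OEt2 (1.5 equiv, dropwise), −78 °C, 2 h; aq NaHCO3
Reagents that add atoms: none
Why: Proposed new method: the known Hoppe asymmetric deprotonation removes the pro-S hydrogen next to the carbamate oxygen and gives the chelated, configurationally stable (S)-organolithium 8, and the new part is its BF3-assisted SN2 attack on the unsubstituted carbon of 7 at −78 °C, which should go with retention at the carbanion carbon (SE2ret, as in other substitutions of non-benzylic lithiated carbamates) to set C3 as R while the C5–O bond of 7 stays untouched (S) and the new alkoxide is held as its fluoroborate so that it cannot attack the carbamate; the closest known reaction types are BF3-promoted epoxide opening by alkyllithiums and α-alkoxyalkyllithiums and the retentive alkylation of sparteine-derived lithiated carbamates.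

**Step 4**
Reactants: 9
Product: 10 (3R,5S)-1-[3-methoxy-4-(triisopropylsilyloxy)phenyl]dodecane-3,5-diol (syn-1,3-diol)
Conditions: LiAlH4, THF, reflux; H2O, aq NaOH work-up
Reagents that add atoms: none
Why: LiAlH4 adds hydride to the carbamate carbonyl and expels the C3 alkoxide (reductive carbamate cleavage), so only the acyl C–O bond breaks, both stereocentres are kept, and the hindered aryl TIPS ether and the aryl methyl ether are not attacked.

**Step 5**
Reactants: 10
Product: 12 (3R,5S)-1-(4-hydroxy-3-methoxyphenyl)dodecane-3,5-diyl diacetate, via silylated diacetate 11 (not isolated)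
Conditions: Ac2O, Et3N, DMAP (cat.), CH2Cl2, rt; MeOH; then AcOH, TBAF, THF, 0 °C
Reagents that add atoms: acetic anhydride CC(=O)OC(C)=O
Why: DMAP-catalysed acetylation takes place at the two secondary oxygens with retention while the phenol is still masked, MeOH destroys the excess anhydride, and fluoride-driven desilylation buffered by AcOH then frees the phenol without acetate cleavage or migration.

Stereochemical note: 8 is expected with an enantiomer ratio of about 97:3. With enantiopure 7, the minor enantiomer of 8 ends up as the anti diastereomer, which is removed by chromatography at 9 or 10.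

## Compound list

1 | 4-(3-hydroxypropyl)-2-methoxyphenol (dihydroconiferyl alcohol) | COc1cc(CCCO)ccc1O | starting material
2 | 3-[3-methoxy-4-(triisopropylsilyloxy)phenyl]propan-1-ol | COc1cc(CCCO)ccc1O[Si](C(C)C)(C(C)C)C(C)C | intermediate
3 | 3-[3-methoxy-4-(triisopropylsilyloxy)phenyl]propyl N,N-diisopropylcarbamate | COc1cc(CCCOC(=O)N(C(C)C)C(C)C)ccc1O[Si](C(C)C)(C(C)C)C(C)C | intermediate
4 | (S)-epichlorohydrin | ClC[C@@H]1CO1 | starting material
5 | n-hexylmagnesium bromide | CCCCCC[Mg]Br | starting material
6 | (S)-1-chlorononan-2-ol | CCCCCCC[C@H](O)CCl | intermediate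
7 | (S)-2-heptyloxirane | CCCCCCC[C@H]1CO1 | intermediate
8 | (S)-1-lithio-3-[3-methoxy-4-(triisopropylsilyloxy)phenyl]propyl N,N-diisopropylcarbamate, present as its (−)-sparteine complex (diamine left out of the SMILES) | [Li][C@@H](CCc1ccc(O[Si](C(C)C)(C(C)C)C(C)C)c(OC)c1)OC(=O)N(C(C)C)C(C)C | intermediate
9 | (3R,5S)-5-hydroxy-1-[3-methoxy-4-(triisopropylsilyloxy)phenyl]dodecan-3-yl N,N-diisopropylcarbamate | CCCCCCC[C@@H](C[C@@H](CCc1ccc(O[Si](C(C)C)(C(C)C)C(C)C)c(OC)c1)OC(=O)N(C(C)C)C(C)C)O | intermediate
10 | (3R,5S)-1-[3-methoxy-4-(triisopropylsilyloxy)phenyl]dodecane-3,5-diol | CCCCCCC[C@@H](C[C@@H](CCc1ccc(O[Si](C(C)C)(C(C)C)C(C)C)c(OC)c1)O)O | intermediate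
11 | (3R,5S)-1-[3-methoxy-4-(triisopropylsilyloxy)phenyl]dodecane-3,5-diyl diacetate | CCCCCCC[C@@H](C[C@@H](CCc1ccc(O[Si](C(C)C)(C(C)C)C(C)C)c(OC)c1)OC(C)=O)OC(C)=O | intermediate
12 | (3R,5S)-1-(4-hydroxy-3-methoxyphenyl)dodecane-3,5-diyl diacetate | CCCCCCC[C@@H](C[C@@H](CCc1ccc(O)c(OC)c1)OC(C)=O)OC(C)=O | target

## Step count and risks

Total step count: 5.
Longest linear sequence: 4 (steps 1, 3, 4, 5; the branch through step 2 is equally long).

**Most likely to fail: step 3.**
- Risk: the hindered, sparteine-bound carbanion may be captured by BF3 faster than it opens the epoxide.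
- Fallback: it sets out from 3 (through the same 8) and comes back at 10, so step 4 is skipped.
- 1-Nonene is diborated with B2pin2 under Pt(dba)3 and the TADDOL-derived phosphonite enantiomer that delivers (R)-1,2-bis(pinacolatoboryl)nonane F1.
- At −78 °C, 8 adds with retention to the less hindered primary boron of F1 and gives the lithium boronate complex F2.
- In refluxing Et2O, F2 undergoes a stereospecific 1,2-metallate rearrangement with loss of the carbamate to give the (3R,5S)-1,3-bis(boronic ester) F3.
- NaBO3·4H2O in THF/H2O oxidises both C–B bonds with retention to give 10.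

**Second: step 4.**
- Risk: the forcing hydride conditions may erode the aryl silyl ether and give mixtures.
- Fallback: it sets out from 9 and comes back at 12.
- LiAlH4 in refluxing THF, followed by TBAF on the crude material, removes the carbamate and all remaining silyl ether to give (3R,5S)-[8]-gingerdiol F4.
- Exhaustive acetylation (Ac2O, pyridine, DMAP) gives the triacetate F5.
- Pyrrolidine (1.1 equiv, MeCN, 0 °C) aminolyses only the aryl acetate, which reacts far faster than the secondary alkyl acetates, and gives 12.

**Third: step 1.**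
- Risk: silylation may not stay on the phenol.
- Fallback: it sets out from 1 and comes back at 2.
- Both oxygens are silylated (TIPSCl, imidazole, DMF) to give the bis(triisopropylsilyl) ether F6.
- The alkyl silyl ether alone is cleaved with 1% HCl in aqueous EtOH, because aryl silyl ethers are much more stable to acid.
- This gives 2, now isolated, which is carbamoylated as in the second half of step 1.

## Further compounds

F1 | step 3 | (R)-2,2'-(nonane-1,2-diyl)bis(4,4,5,5-tetramethyl-1,3,2-dioxaborolane) | CCCCCCC[C@@H](CB1OC(C)(C)C(C)(C)O1)B2OC(C)(C)C(C)(C)O2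
F2 | step 3 | lithium boronate complex from 8 and the primary boron of F1 | [Li+].CCCCCCC[C@@H](C[B-]1(OC(C)(C)C(C)(C)O1)[C@@H](CCc2ccc(O[Si](C(C)C)(C(C)C)C(C)C)c(OC)c2)OC(=O)N(C(C)C)C(C)C)B3OC(C)(C)C(C)(C)O3
F3 | step 3 | (3R,5S)-1-[3-methoxy-4-(triisopropylsilyloxy)phenyl]dodecane-3,5-diyl bis(pinacol boronate) | CCCCCCC[C@@H](C[C@@H](CCc1ccc(O[Si](C(C)C)(C(C)C)C(C)C)c(OC)c1)B2OC(C)(C)C(C)(C)O2)B3OC(C)(C)C(C)(C)O3
F4 | step 4 | (3R,5S)-1-(4-hydroxy-3-methoxyphenyl)dodecane-3,5-diol, (3R,5S)-[8]-gingerdiol | CCCCCCC[C@@H](C[C@@H](CCc1ccc(O)c(OC)c1)O)O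
F5 | step 4 | (3R,5S)-1-(4-acetoxy-3-methoxyphenyl)dodecane-3,5-diyl diacetate | CCCCCCC[C@@H](C[C@@H](CCc1ccc(OC(C)=O)c(OC)c1)OC(C)=O)OC(C)=O
F6 | step 1 | triisopropyl{3-[3-methoxy-4-(triisopropylsilyloxy)phenyl]propoxy}silane | COc1cc(CCCO[Si](C(C)C)(C(C)C)C(C)C)ccc1O[Si](C(C)C)(C(C)C)C(C)C
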